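**Retrosynthetic overview** (side-chain locants follow the dodeca-3,7-dien-2-yl name; C2′ is the stereocentre on coumarin C3, read from the SMILES as 2′S,3′E,7′Z)
- The C3–C2′ bond, the C2′ stereocentre and the 3′E alkene come from one aromatic Claisen ([3,3]) shift of an (R)-configured secondary allyl 4-O-ether of 4-hydroxy-7-methoxycoumarin, which passes through a non-aromatic chromane-2,4-dione.
- That ether comes from Mitsunobu inversion of an (S)-allylic alcohol with the coumarin enol, run in the same pot as the shift (last step).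
- The (S)-alcohol comes from a C6′–C7′ B-alkyl Suzuki coupling of the 9-BBN adduct of (3S,4E)-4-methylhexa-1,4-dien-3-ol with a (Z)-β-iodoenone, which fixes the 7′Z enone.
- The dienol comes from tiglaldehyde and vinylmagnesium bromide, then Sharpless kinetic resolution; the iodoenone comes from isovaleryl chloride and propyne, then anti-hydroiodination.
- Ring order: the benzene ring is bought (paeonol); the pyranone ring is closed first (paeonol + diethyl carbonate); no other ring is made.

**Route**

Step 1
Reactants: 1 1-(2-hydroxy-4-methoxyphenyl)ethan-1-one (paeonol); 2 diethyl carbonate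
Product: 4 4-hydroxy-7-methoxy-2H-chromen-2-one, via β-keto ester 3 (not isolated)
Conditions: NaH (3 equiv), PhMe, 110 °C; then aq HCl
Reagents that add atoms: none
Why: Claisen-type C-acylation of the ketone enolate by diethyl carbonate gives the β-keto ester, whose phenoxide lactonises onto the ester (the standard 4-hydroxycoumarin synthesis from o-hydroxyacetophenones); no stereocentre is formed.

Step 2
Reactants: 5 3-methylbutanoyl chloride; 6 propyne
Product: 7 6-methylhept-2-yn-4-one
Conditions: PdCl2(PPh3)2 (2 mol%), CuI (4 mol%), Et3N (1.05 equiv), THF, 0 °C → rt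
Reagents that add atoms: none
Why: Acyl Sonogashira coupling, in which zerovalent palladium (formed from PdCl2(PPh3)2) inserts into the C–Cl bond of 5, the propynyl group is delivered by CuI/Et3N and reductive elimination gives the ynone, while only one equivalent of amine at or below room temperature keeps ketene formation low.

Step 3
Reactants: 7 6-methylhept-2-yn-4-one
Product: 8 (2Z)-2-iodo-6-methylhept-2-en-4-one
Conditions: NaI (1.5 equiv), AcOH, rt, 2 h, dark
Reagents that add atoms: sodium iodide, [Na+].[I-]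
Why: Conjugate hydroiodination of the ynone, in which iodide adds to the β-carbon and the allenol is protonated anti, gives the (Z)-β-iodoenone (iodine cis to the carbonyl) under kinetic control.

Step 4
Reactants: 9 (2E)-2-methylbut-2-enal (tiglaldehyde); 10 vinylmagnesium bromide
Product: 11 rac-(4E)-4-methylhexa-1,4-dien-3-ol
Conditions: THF, −78 → 0 °C; aqueous work-up
Reagents that add atoms: none
Why: Grignard 1,2-addition to the α-methyl enal gives the racemic dienol and leaves the (E)-trisubstituted alkene unchanged.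

Step 5
Reactants: 11 rac-(4E)-4-methylhexa-1,4-dien-3-ol
Product: 12 (3S,4E)-4-methylhexa-1,4-dien-3-ol
Conditions: Ti(OiPr)4 (10 mol%), D-(−)-DIPT (15 mol%), t-BuOOH (0.6 equiv), 4 Å MS, CH2Cl2, −20 °C, to ca. 58% conversion
Reagents that add atoms: none
Why: Sharpless kinetic resolution, in which the Ti(OiPr)4/D-(−)-tartrate catalyst epoxidises the (R)-enantiomer at its (E)-trisubstituted alkene far faster than the (S)-enantiomer (the vinyl group is much less reactive), so the unreacted (S)-alcohol is recovered in high ee (expected ≥98%, maximum yield about 40–45%).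

Step 6
Reactants: 12 (3S,4E)-4-methylhexa-1,4-dien-3-ol; 8 (2Z)-2-iodo-6-methylhept-2-en-4-one
Product: 14 (5Z,9S,10E)-9-hydroxy-2,6,10-trimethyldodeca-5,10-dien-4-one, via bis-boryl adduct 13 (not isolated)
Conditions: 9-BBN (2.2 equiv), THF, 0 °C → rt; then 3 M aq K3PO4, 8, PdCl2(dppf) (5 mol%), AsPh3 (5 mol%), DMF, rt
Reagents that add atoms: none
Why: B-alkyl Suzuki–Miyaura coupling, in which 9-BBN adds anti-Markovnikov to the monosubstituted alkene only (the hydroxyl is masked in the flask as its borinate and residual B–H is destroyed by the aqueous base before 8 is added) and the primary alkylborane couples with the β-iodoenone with retention of the Z geometry, the carbinol centre being untouched.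

Step 7
Reactants: 14 (5Z,9S,10E)-9-hydroxy-2,6,10-trimethyldodeca-5,10-dien-4-one; 4 4-hydroxy-7-methoxy-2H-chromen-2-one
Product: 17 4-hydroxy-7-methoxy-3-[(2S,3E,7Z)-3,7,11-trimethyl-9-oxododeca-3,7-dien-2-yl]-2H-chromen-2-one, via allyl ether 15 (not isolated), via chromane-2,4-dione 16 (not isolated)
Conditions: PPh3 (1.2 equiv), DIAD (1.2 equiv), 4 (1.3 equiv), THF/PhMe (1:4), 0 °C → rt, 2 h; then 120 °C (sealed tube), 8 h
Reagents that add atoms: none
Why: The Mitsunobu reaction O-alkylates the acidic coumarin enol by SN2 with inversion to give the (R)-allyl ether, and on heating an aromatic Claisen rearrangement breaks the aromaticity of the pyranone ring through a chair transition state (side chain and butenyl methyl both pseudo-equatorial) that transfers chirality suprafacially from C–O to C–C, setting C2′ (S) and the 3′E alkene together before the chromane-2,4-dione re-enolises to the 4-hydroxycoumarin, the minor 2-O-alkyl chromone isomer converging on the same product by the same shift.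

**Compound list**
1 | 1-(2-hydroxy-4-methoxyphenyl)ethan-1-one (paeonol) | COc1ccc(C(C)=O)c(O)c1 | starting material
2 | diethyl carbonate | CCOC(=O)OCC | starting material
3 | ethyl 3-(2-hydroxy-4-methoxyphenyl)-3-oxopropanoate (formed as its sodium salt, not isolated) | COc1ccc(C(=O)CC(=O)OCC)c(O)c1 | intermediate
4 | 4-hydroxy-7-methoxy-2H-chromen-2-one | COc1ccc2c(O)cc(=O)oc2c1 | intermediate
5 | 3-methylbutanoyl chloride (isovaleryl chloride) | CC(C)CC(Cl)=O | starting material
6 | propyne | CC#C | starting material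
7 | 6-methylhept-2-yn-4-one | CC#CC(=O)CC(C)C | intermediate
8 | (2Z)-2-iodo-6-methylhept-2-en-4-one | C/C(I)=C/C(=O)CC(C)C | intermediate
9 | (2E)-2-methylbut-2-enal (tiglaldehyde) | C/C=C(\C)C=O | starting material
10 | vinylmagnesium bromide | C=C[Mg]Br | starting material
11 | rac-(4E)-4-methylhexa-1,4-dien-3-ol | C/C=C(\C)C(O)C=C | intermediate
12 | (3S,4E)-4-methylhexa-1,4-dien-3-ol | C/C=C(\C)[C@@H](O)C=C | intermediate
13 | 9-[(3S,4E)-3-(9-borabicyclo[3.3.1]nonan-9-yloxy)-4-methylhex-4-en-1-yl]-9-borabicyclo[3.3.1]nonane (not isolated) | C/C=C(\C)[C@@H](OB1C2CCCC1CCC2)CCB1C2CCCC1CCC2 | intermediate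
14 | (5Z,9S,10E)-9-hydroxy-2,6,10-trimethyldodeca-5,10-dien-4-one | C/C=C(\C)[C@@H](O)CC/C(C)=C\C(=O)CC(C)C | intermediate
15 | 7-methoxy-4-{[(2E,4R,7Z)-3,7,11-trimethyl-9-oxododeca-2,7-dien-4-yl]oxy}-2H-chromen-2-one (not isolated) | C/C=C(\C)[C@H](Oc1cc(=O)oc2cc(OC)ccc12)CC/C(C)=C\C(=O)CC(C)C | intermediate
16 | (3R)-7-methoxy-3-[(2R,3E,7Z)-3,7,11-trimethyl-9-oxododeca-3,7-dien-2-yl]chromane-2,4-dione (not isolated; same spatial arrangement at the side-chain centre as in 17, descriptor changes by priority only) | COc1ccc2c(c1)OC(=O)[C@H]([C@@H](C)/C(C)=C/CC/C(C)=C\C(=O)CC(C)C)C2=O | intermediate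
17 | 4-hydroxy-7-methoxy-3-[(2S,3E,7Z)-3,7,11-trimethyl-9-oxododeca-3,7-dien-2-yl]-2H-chromen-2-one (CNP0223069.2) | COc1ccc2c(O)c([C@@H](C)/C(C)=C/CC/C(C)=C\C(=O)CC(C)C)c(=O)oc2c1 | target

**Totals**
Total step count: 7. Longest linear sequence: 4 steps (9 → 11 → 12 → 14 → 17; the branch 5 → 7 → 8 → 14 → 17 is equally long).

**Steps most likely to fail, and fallbacks**

Step 7 (one-pot Mitsunobu and Claisen shift). The risks are SN2′ or C-alkylation and partial ionisation in the Mitsunobu stage, Z → E drift of the enone at 120 °C in the presence of phosphorus by-products, and some Z-alkene from the minor chair with the chain axial. The fallback keeps the same chirality relay but takes the enone out of the thermal step and joins it last; it sets out from 12 and comes back to the route at 17. Iridium-catalysed hydroboration of the vinyl group of 12 (HBpin, [Ir(cod)Cl]2, dppm, CH2Cl2, rt, methanolic work-up) gives (3S,4E)-4-methyl-1-(4,4,5,5-tetramethyl-1,3,2-dioxaborolan-2-yl)hex-4-en-3-ol F1. Mitsunobu reaction of F1 with 4 (PPh3, DIAD, PhMe, 0 °C → rt) gives 7-methoxy-4-{[(3R,4E)-4-methyl-1-(4,4,5,5-tetramethyl-1,3,2-dioxaborolan-2-yl)hex-4-en-3-yl]oxy}-2H-chromen-2-one F2, which is isolated, freed of by-products and heated alone (PhMe, 120 °C). The same [3,3] shift then passes through (3R)-7-methoxy-3-[(2R,3E)-3-methyl-6-(4,4,5,5-tetramethyl-1,3,2-dioxaborolan-2-yl)hex-3-en-2-yl]chromane-2,4-dione F3 and gives 4-hydroxy-7-methoxy-3-[(2S,3E)-3-methyl-6-(4,4,5,5-tetramethyl-1,3,2-dioxaborolan-2-yl)hex-3-en-2-yl]-2H-chromen-2-one F4. A final Suzuki–Miyaura coupling of the primary alkylboronate F4 with iodoenone 8 (Pd(OAc)2, RuPhos, aq K3PO4, PhMe, 60–70 °C) forms the C6′–C7′ bond and gives 17.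

Step 6 (hydroboration and B-alkyl Suzuki coupling). The risks are attack of aqueous base on the β-iodoenone, and oxa-Michael closure or Z → E drift of hydroxy enone 14 under basic palladium conditions. The fallback couples at the ester oxidation level and builds the ketone afterwards; it sets out from 12 (through its in-flask adduct 13) and comes back at 14. Adduct 13 is coupled with commercial ethyl (2Z)-3-iodobut-2-enoate under the same palladium conditions to give ethyl (2Z,6S,7E)-6-hydroxy-3,7-dimethylnona-2,7-dienoate F5. Treatment with MeNHOMe·HCl and isopropylmagnesium chloride (THF, −20 °C) gives (2Z,6S,7E)-6-hydroxy-N-methoxy-N,3,7-trimethylnona-2,7-dienamide F6. Isobutylmagnesium bromide (3 equiv, THF, −20 → 0 °C, cold citric acid quench) then gives 14.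

Step 2 (acyl Sonogashira coupling). The risks are ketene formation from the enolisable acid chloride with Et3N and the handling of gaseous propyne. The fallback is a Weinreb ketone synthesis; it sets out from 5 and comes back at 7. Acid chloride 5 with MeNHOMe·HCl and pyridine (CH2Cl2, 0 °C) gives N-methoxy-N,3-dimethylbutanamide F7, and 1-propynylmagnesium bromide (THF, 0 °C) converts F7 into 7.

**Further compounds**
F1 | step 7 | (3S,4E)-4-methyl-1-(4,4,5,5-tetramethyl-1,3,2-dioxaborolan-2-yl)hex-4-en-3-ol | C/C=C(\C)[C@@H](O)CCB1OC(C)(C)C(C)(C)O1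
F2 | step 7 | 7-methoxy-4-{[(3R,4E)-4-methyl-1-(4,4,5,5-tetramethyl-1,3,2-dioxaborolan-2-yl)hex-4-en-3-yl]oxy}-2H-chromen-2-one | C/C=C(\C)[C@H](Oc1cc(=O)oc2cc(OC)ccc12)CCB3OC(C)(C)C(C)(C)O3
F3 | step 7 | (3R)-7-methoxy-3-[(2R,3E)-3-methyl-6-(4,4,5,5-tetramethyl-1,3,2-dioxaborolan-2-yl)hex-3-en-2-yl]chromane-2,4-dione | COc1ccc2c(c1)OC(=O)[C@H]([C@@H](C)/C(C)=C/CCB3OC(C)(C)C(C)(C)O3)C2=O
F4 | step 7 | 4-hydroxy-7-methoxy-3-[(2S,3E)-3-methyl-6-(4,4,5,5-tetramethyl-1,3,2-dioxaborolan-2-yl)hex-3-en-2-yl]-2H-chromen-2-one | COc1ccc2c(O)c([C@@H](C)/C(C)=C/CCB3OC(C)(C)C(C)(C)O3)c(=O)oc2c1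
F5 | step 6 | ethyl (2Z,6S,7E)-6-hydroxy-3,7-dimethylnona-2,7-dienoate | C/C=C(\C)[C@@H](O)CC/C(C)=C\C(=O)OCC
F6 | step 6 | (2Z,6S,7E)-6-hydroxy-N-methoxy-N,3,7-trimethylnona-2,7-dienamide | C/C=C(\C)[C@@H](O)CC/C(C)=C\C(=O)N(C)OC
F7 | step 2 | N-methoxy-N,3-dimethylbutanamide | CC(C)CC(=O)N(C)OC
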